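**Retrosynthetic overview**
1. Germacrane numbering is used. Ring A is the 3(2H)-furanone (O, C3, C2, C1, C10), ring B the α-methylene-γ-butyrolactone (O, C6, C7, C11, C12), and ring C the nine-membered oxonine (O, C3, C4, C5, C6, C7, C8, C9, C10).
2. The last disconnection is C9–C10 (aldol retron C9–OH/C10/C1=O). Ring C opens to a furanone–aldehyde that lacks the C9 and C10 stereocentres, and its two C10–H epimers share one planar aromatic enol, a 3-silyloxyfuran.
3. Enabling feature: C10 is C2 of ring A, flanked by the ring oxygen and the C1 ketone, so it enolises to an aromatic furan and is that furan's most nucleophilic carbon. The cis fusion of ring B at C6/C7 and the Z C4=C5 alkene hold the furan arm and the C8–C9 aldehyde arm side by side.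
4. Ring A comes from gold cycloisomerisation (O–C3) of an α′-hydroxy ynone, made by acylating a terminal alkyne (C1–C2) with a lactic acid chloride. The C8 ester and C9 aldehyde come from the glyceraldehyde acetonide unit.
5. Ring B and C6/C7 come from a Barbier union (C6–C7) of a (Z)-enynal with a glyceraldehyde-derived 2-(bromomethyl)acrylate, followed by lactonisation. Ring order: B (step 5), A (step 14), C (step 15).

Key step: step 15

Remark: racemic lactic acid is used on purpose, so C10 is carried as a mixture of epimers (drawn without configuration) until step 15 converges them; germacrane locants are used for all intermediates.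

**Step 1**
Reactants: 1 1,2:5,6-di-O-isopropylidene-D-mannitol
Product: 2 (R)-2,2-dimethyl-1,3-dioxolane-4-carbaldehyde
Conditions: NaIO4, sat. aq. NaHCO3, CH2Cl2, rt
Reagents that add atoms: none
Why: Periodate glycol cleavage of the central diol should give two equivalents of the aldehyde, whose stereocentre (the future C8) is taken unchanged from the chiral pool.

**Step 2**
Reactants: 2 (R)-2,2-dimethyl-1,3-dioxolane-4-carbaldehyde; 3 methyl acrylate
Product: 4 methyl 2-{hydroxy[(4R)-2,2-dimethyl-1,3-dioxolan-4-yl]methyl}prop-2-enoate (both carbinol epimers)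
Conditions: DABCO (0.5 equiv), 1,4-dioxane/H2O (1:1), rt
Reagents that add atoms: none
Why: Morita–Baylis–Hillman reaction joins C7 to C11, and the new carbinol centre need not be controlled because step 3 erases it.

**Step 3**
Reactants: 4 Morita–Baylis–Hillman adduct
Product: 5 methyl (2Z)-2-(bromomethyl)-3-[(4S)-2,2-dimethyl-1,3-dioxolan-4-yl]prop-2-enoate
Conditions: NBS, Me2S, CH2Cl2, 0 °C to rt
Reagents that add atoms: N-bromosuccinimide, O=C1CCC(=O)N1Br
Why: Corey–Kim-type activation of the allylic alcohol followed by SN2′ attack of bromide should funnel both epimers into the favoured Z acrylate (C8 cis to CH2Br) under near-neutral conditions that spare the acetonide.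

**Step 4**
Reactants: 6 (2Z)-3-methylpent-2-en-4-yn-1-ol
Product: 7 (2Z)-3-methylpent-2-en-4-ynal
Conditions: activated MnO2, CH2Cl2, rt, filtered solution used at once
Reagents that add atoms: none
Why: Neutral heterogeneous allylic oxidation with MnO2 should give the volatile enynal without loss of the Z geometry that becomes the C4=C5 alkene.

**Step 5**
Reactants: 5 allylic bromide; 7 (Z)-enynal
Product: 10 (4S,5S)-4-[(4S)-2,2-dimethyl-1,3-dioxolan-4-yl]-3-methylidene-5-[(1Z)-2-methylbut-1-en-3-yn-1-yl]oxolan-2-one (6,7-cis lactone; 6S,7S,8S), via allylindium reagent 8 (not isolated), via syn hydroxy ester 9 (not isolated)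
Conditions: In (powder), THF/H2O (1:1), rt; extract, then PPTS (cat.), toluene, 60 °C
Reagents that add atoms: none
Why: In this Barbier 2-(alkoxycarbonyl)allylation and acid lactonisation the allylindium keeps C8 cis to CH2In, so the closed chair transition state places C8 axial and gives the 6,7-syn adduct (cis lactone), while allylic 1,3-strain holds C8–H inside so that the aldehyde bonds to the C7 face anti to the C8–C9 bond with C8–O outside, setting 6S,7S from the 8S centre.

**Step 6**
Reactants: 10 lactone acetonide
Product: 11 (4R,5S)-4-[(1S)-1,2-dihydroxyethyl]-3-methylidene-5-[(1Z)-2-methylbut-1-en-3-yn-1-yl]oxolan-2-one (same spatial arrangement; the C7 descriptor changes by priority only)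
Conditions: AcOH/H2O (4:1), 40 °C
Reagents that add atoms: none
Why: Mild acidic acetal hydrolysis frees the C8/C9 diol, and the absence of base keeps the 6,12-lactone from migrating to O8.

**Step 7**
Reactants: 11 diol
Product: 12 C9 tert-butyldimethylsilyl ether of 11 (C8–OH free; 6S,7R,8S)
Conditions: TBSCl, imidazole, CH2Cl2, 0 °C
Reagents that add atoms: tert-butyldimethylsilyl chloride, CC(C)(C)[Si](C)(C)Cl
Why: Sterically controlled silylation should take the primary C9 hydroxyl only.

**Step 8**
Reactants: 12 C9 silyl ether; 13 methacrylic anhydride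
Product: 14 C8 methacrylate of 12 (6S,7S,8S)
Conditions: DMAP (cat.), Et3N, CH2Cl2, 0 °C to rt
Reagents that add atoms: none
Why: DMAP-catalysed acylation installs the target ester at O8 with retention, since the C8–O bond is not touched.

**Step 9**
Reactants: 15 DL-lactic acid (anhydrous grade)
Product: 16 tert-butyldimethylsilyl 2-[(tert-butyldimethylsilyl)oxy]propanoate (racemic)
Conditions: TBSCl (2.2 equiv), imidazole, DMF, rt
Reagents that add atoms: tert-butyldimethylsilyl chloride, CC(C)(C)[Si](C)(C)Cl
Why: Exhaustive silylation protects the hydroxyl and turns the acid into a silyl ester ready for neutral conversion into the chloride.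

**Step 10**
Reactants: 16 bis-silylated lactic acid
Product: 17 2-[(tert-butyldimethylsilyl)oxy]propanoyl chloride (racemic)
Conditions: (COCl)2, DMF (cat.), CH2Cl2, 0 °C to rt
Reagents that add atoms: oxalyl chloride, O=C(Cl)C(=O)Cl
Why: Silyl esters react with oxalyl chloride and catalytic DMF to give acid chlorides without free HCl, so the silyl ether survives.

**Step 11**
Reactants: 14 terminal enyne; 17 acid chloride
Product: 18 ynone carrying C10–OTBS and C9–OTBS (6S,7S,8S; C10 epimers)
Conditions: PdCl2(PPh3)2 (2 mol %), CuI (4 mol %), Et3N (1.5 equiv), THF, rt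
Reagents that add atoms: none
Why: Acyl Sonogashira coupling forms C1–C2 under conditions mild enough for the lactone, the methacrylate and both Michael acceptors.

**Step 12**
Reactants: 18 bis-silyl ynone
Product: 19 α′-hydroxy ynone with free C9 primary alcohol (6S,7S,8S; C10 epimers)
Conditions: HF·pyridine, pyridine, THF, 0 °C
Reagents that add atoms: none
Why: Fluoride cleaves both silyl ethers in one operation, and the acidic medium slows a methacryloyl shift from O8 to O9.

**Step 13**
Reactants: 19 diol
Product: 20 C9 aldehyde with the α′-hydroxy ynone intact (6S,7S,8S; C10 epimers)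
Conditions: TEMPO (10 mol %), PhI(OAc)2, CH2Cl2, rt
Reagents that add atoms: none
Why: The oxoammonium oxidation is selective for the primary alcohol over the electron-poor secondary α-hydroxy ketone, and being base-free it should neither epimerise C8 nor move the ester.

**Step 14**
Reactants: 20 hydroxy ynone aldehyde
Product: 21 2-methyl-3(2H)-furanone aldehyde, ring A closed (6S,7S,8S; C10 epimers)
Conditions: (4-CF3C6H4)3PAuCl (5 mol %), AgOTf (5 mol %), toluene, rt
Reagents that add atoms: none
Why: In this known cycloisomerisation of α′-hydroxy ynones to 3(2H)-furanones, cationic monovalent gold activates C2≡C3, the C10 hydroxyl adds 5-endo-dig to C3 and protodeauration follows, leaving aldehyde and esters untouched.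

**Step 15**
Reactants: 21 furanone aldehyde
Product: 23 C9 triethylsilyl ether of the target (4Z,6S,7S,8S,9R,10R), via 3-triethylsilyloxyfuran 22 (not isolated)
Conditions: TESOTf (3 equiv), iPr2NEt (3 equiv), CH2Cl2 (1 mM, slow addition of 21), −78 to −20 °C
Reagents that add atoms: triethylsilyl trifluoromethanesulfonate, CC[Si](CC)(CC)OS(=O)(=O)C(F)(F)F
Why: Proposed new method: TESOTf and iPr2NEt enolise only C10–H of ring A, because that enol is an aromatic furan, so both C10 epimers of 21 converge on planar 22, whose C10 then adds to the TESOTf-activated C9 aldehyde through an open Mukaiyama aldol transition state with silyl transfer to O9, which dearomatises the furan back to the furanone. The closest known reaction types are the intermolecular Lewis acid aldol addition of 2-alkyl-3-silyloxyfurans to aldehydes at C2 of the furan and the R3SiOTf/amine silylative cycloaldolisation of butenolide-tethered aldehydes through transient silyloxyfurans, but no ring has yet been closed at C2 of a 3-silyloxyfuran. Ring C closes in the 9-(enolexo)-exo-trig mode, and the ten-membered carbocycle C1–C10 that closes with it reads as 10-(enolendo)-exo-trig. C10 is set by the choice of furan face, since the chain must arch over the furan and only one face lets ring B (C11 and O6) sit on the convex outside of the forming ring with C14 pointing away, whereas the other face drives C11 against the furan oxygen. C9 is set by the aldehyde rotamer, since the tether forces C10 to arrive gauche to C7, the C8–O(acyl) and C9=O dipoles stay antiparallel and C9=O lies antiperiplanar to the C1–OSi bond away from the silyl group, which together expose the face that gives the 8,9-syn 9R carbinol that an untethered nucleophile would not favour. The step needs enolisation of the furanone before the aldehyde, attack through C10 rather than C2, and ring closure rather than oligomerisation, secured respectively by the aromatic enol, by the oxygen-flanked position of C10, and by high dilution together with the U-shape imposed by the cis lactone and the Z alkene.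

**Step 16**
Reactants: 23 C9 triethylsilyl ether
Product: 24 target, (4Z,6S,7S,8S,9R,10R)-9-hydroxy-8-methacryloyloxy-1-oxo-3,10-epoxygermacra-2,4,11(13)-trien-12,6-olide
Conditions: HF·pyridine, THF, 0 °C
Reagents that add atoms: none
Why: Acidic fluoride desilylation frees the C9 carbinol without base, so neither retro-aldol opening nor acyl migration is triggered, and elimination is impossible at the quaternary C10.

**Compound list**
1 | 1,2:5,6-di-O-isopropylidene-D-mannitol | CC1(C)OC[C@@H](O1)[C@@H](O)[C@H](O)[C@H]1COC(C)(C)O1 | starting material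
2 | (R)-2,2-dimethyl-1,3-dioxolane-4-carbaldehyde | CC1(C)OC[C@@H](O1)C=O | intermediate
3 | methyl acrylate | C=CC(=O)OC | starting material
4 | Morita–Baylis–Hillman adduct (carbinol epimers) | COC(=O)C(=C)C(O)[C@H]1COC(C)(C)O1 | intermediate
5 | (Z)-2-(bromomethyl)acrylate with (4S)-dioxolanyl group | COC(=O)/C(CBr)=C/[C@H]1COC(C)(C)O1 | intermediate
6 | (2Z)-3-methylpent-2-en-4-yn-1-ol | C#C/C(C)=C\CO | starting material
7 | (2Z)-3-methylpent-2-en-4-ynal | C#C/C(C)=C\C=O | intermediate
8 | allylindium reagent, drawn as the dibromide (not isolated) | COC(=O)/C(C[In](Br)Br)=C/[C@H]1COC(C)(C)O1 | intermediate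
9 | methyl (3S,4S,5Z)-3-[(4S)-2,2-dimethyl-1,3-dioxolan-4-yl]-4-hydroxy-6-methyl-2-methylideneoct-5-en-7-ynoate (not isolated) | CC1(C)OC[C@@H](O1)[C@@H](C(=C)C(=O)OC)[C@@H](O)/C=C(/C)C#C | intermediate
10 | cis lactone acetonide (6S,7S,8S) | CC1(C)OC[C@@H](O1)[C@H]2C(=C)C(=O)O[C@H]2/C=C(/C)C#C | intermediate
11 | C8,C9 diol | OC[C@@H](O)[C@H]1C(=C)C(=O)O[C@H]1/C=C(/C)C#C | intermediate
12 | C9 TBS ether, C8–OH free | CC(C)(C)[Si](C)(C)OC[C@@H](O)[C@H]1C(=C)C(=O)O[C@H]1/C=C(/C)C#C | intermediate
13 | methacrylic anhydride | C=C(C)C(=O)OC(=O)C(C)=C | starting material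
14 | C8 methacrylate, C9 TBS ether | C=C(C)C(=O)O[C@H](CO[Si](C)(C)C(C)(C)C)[C@H]1C(=C)C(=O)O[C@H]1/C=C(/C)C#C | intermediate
15 | DL-lactic acid | CC(O)C(=O)O | starting material
16 | TBS 2-(TBS-oxy)propanoate | CC(O[Si](C)(C)C(C)(C)C)C(=O)O[Si](C)(C)C(C)(C)C | intermediate
17 | 2-(TBS-oxy)propanoyl chloride | CC(O[Si](C)(C)C(C)(C)C)C(=O)Cl | intermediate
18 | bis-TBS ynone | C=C(C)C(=O)O[C@H](CO[Si](C)(C)C(C)(C)C)[C@H]1C(=C)C(=O)O[C@H]1/C=C(/C)C#CC(=O)C(C)O[Si](C)(C)C(C)(C)C | intermediate
19 | α′-hydroxy ynone with C9 alcohol | C=C(C)C(=O)O[C@H](CO)[C@H]1C(=C)C(=O)O[C@H]1/C=C(/C)C#CC(=O)C(C)O | intermediate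
20 | α′-hydroxy ynone with C9 aldehyde | C=C(C)C(=O)O[C@H](C=O)[C@H]1C(=C)C(=O)O[C@H]1/C=C(/C)C#CC(=O)C(C)O | intermediate
21 | furanone aldehyde (C10 epimers) | C=C(C)C(=O)O[C@H](C=O)[C@H]1C(=C)C(=O)O[C@H]1/C=C(/C)C1=CC(=O)C(C)O1 | intermediate
22 | 3-triethylsilyloxyfuran aldehyde (not isolated) | C=C(C)C(=O)O[C@H](C=O)[C@H]1C(=C)C(=O)O[C@H]1/C=C(/C)c1cc(O[Si](CC)(CC)CC)c(C)o1 | intermediate
23 | C9 TES ether of the target | C=C(C)C(=O)O[C@H]1[C@H]2C(=C)C(=O)O[C@H]2/C=C(/C)C2=CC(=O)[C@](C)(O2)[C@@H]1O[Si](CC)(CC)CC | intermediate
24 | CNP0252578.4 | C=C(C)C(=O)O[C@H]1[C@H]2C(=C)C(=O)O[C@H]2/C=C(/C)C2=CC(=O)[C@](C)(O2)[C@@H]1O | target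

**Step count**
Total steps: 16. Longest linear sequence: 13 (steps 1, 2, 3, 5, 6, 7, 8, 11, 12, 13, 14, 15, 16).

**Steps most likely to fail**

1. **Step 15.** Three things may go wrong.
   - Oligomerisation may outrun closure because of strain in the bridged transition state.
   - The α-acyloxy aldehyde may be enol-silylated, with loss of the C8 configuration.
   - Attack may occur on the other furan face.

   The fallback uses known chemistry only and inverts the order of ring A and the carbocycle. It sets out from 20, before ring A exists.
   - TMSOTf/Et3N in CH2Cl2 at −78 °C would silylate the C10 hydroxyl and enolise the ketone toward C10, its only α-position, to give the bis(trimethylsilyl) enediol ether F1.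
   - A Mukaiyama aldol macrocyclisation (catalytic TMSOTf, high dilution) of this non-bridged chain, in which the linear C2≡C3 unit spans the ring, would give the ten-membered carbocyclic aldol as its 9,10-bis(trimethylsilyl) ether F2.
   - HF·pyridine would free the 9,10-dihydroxy ynone F3.
   - Gold-catalysed transannular 5-endo-dig addition of the tertiary C10 hydroxyl to C3, under the conditions of step 14, would then close ring A and ring C together as the last event. This closure is already known for ten-membered α′-hydroxy ynones of this germacranolide class. The fallback comes back to the route at 24.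

2. **Step 5.** There may be poor facial selectivity with respect to C8, leakage to the 6,7-anti series through isomerisation of the allylindium, or Z to E drift of the enal. The fallback replaces substrate control by catalyst control. It sets out from 4.
   - Ac2O/pyridine would give the allylic acetate F4.
   - SN2′ borylation with B2pin2 and Pd2(dba)3 would give the configurationally stable pinacol (E)-allylboronate F5, with C8 still cis to the CH2B group.
   - Allylboration of 7 through the closed chair, catalysed by the chiral phosphoric acid (R)-TRIP, would fix the aldehyde face and with it C6 and C7. Work-up would give the hydroxy ester, so the fallback comes back to the route at 9.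

3. **Step 12.** The methacryloyl group may migrate from O8 to the freed primary O9, and ring A may close prematurely during work-up. The fallback never liberates the primary alcohol. It sets out from 11.
   - TESCl/imidazole would give the C9 triethylsilyl ether F6.
   - Acylation with 13 as in step 8 would give the methacrylate F7.
   - Coupling with 17 as in step 11 would give the ynone F8.
   - Swern conditions ((COCl)2, DMSO, CH2Cl2, −78 to −40 °C, then Et3N), which oxidise primary triethylsilyl ethers directly while leaving TBS ethers alone, would give the C9 aldehyde with C10–OTBS retained F9.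
   - HF·pyridine would remove the last silyl group, and the fallback comes back to the route at 20.

**Further compounds**
F1 | step 15 | bis(trimethylsilyl) enediol ether of 20 | C=C(C)C(=O)O[C@H](C=O)[C@H]1C(=C)C(=O)O[C@H]1/C=C(/C)C#CC(O[Si](C)(C)C)=C(C)O[Si](C)(C)C
F2 | step 15 | ten-membered carbocyclic aldol, 9,10-bis(trimethylsilyl) ether (9R,10R) | C=C(C)C(=O)O[C@H]1[C@H]2C(=C)C(=O)O[C@H]2/C=C(/C)C#CC(=O)[C@](C)(O[Si](C)(C)C)[C@@H]1O[Si](C)(C)C
F3 | step 15 | ten-membered 9,10-dihydroxy ynone (9R,10R) | C=C(C)C(=O)O[C@H]1[C@H]2C(=C)C(=O)O[C@H]2/C=C(/C)C#CC(=O)[C@](C)(O)[C@@H]1O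
F4 | step 5 | acetate of 4 | COC(=O)C(=C)C(OC(C)=O)[C@H]1COC(C)(C)O1
F5 | step 5 | pinacol (E)-2-(methoxycarbonyl)allylboronate with (4S)-dioxolanyl group | COC(=O)/C(CB1OC(C)(C)C(C)(C)O1)=C/[C@H]1COC(C)(C)O1
F6 | step 12 | C9 triethylsilyl ether of 11 | CC[Si](CC)(CC)OC[C@@H](O)[C@H]1C(=C)C(=O)O[C@H]1/C=C(/C)C#C
F7 | step 12 | C8 methacrylate of F6 | C=C(C)C(=O)O[C@H](CO[Si](CC)(CC)CC)[C@H]1C(=C)C(=O)O[C@H]1/C=C(/C)C#C
F8 | step 12 | ynone with C9–OTES and C10–OTBS | C=C(C)C(=O)O[C@H](CO[Si](CC)(CC)CC)[C@H]1C(=C)C(=O)O[C@H]1/C=C(/C)C#CC(=O)C(C)O[Si](C)(C)C(C)(C)C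
F9 | step 12 | C9 aldehyde with C10–OTBS | C=C(C)C(=O)O[C@H](C=O)[C@H]1C(=C)C(=O)O[C@H]1/C=C(/C)C#CC(=O)C(C)O[Si](C)(C)C(C)(C)C
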